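In the north-east run the substrate reading falls steadily from 25.4% at 15.0 min to 11.2% at 90.0 min, a pseudo-first-order fall with 0.0109 min⁻¹, which I call the fall rate. Run back to zero time, this line starts at 29.9%, close to the flat 31.3% of the north run. I therefore read the fast early loss as a quick equilibrium holding back a fixed share, with the held-back share still feeding the slow coupling through the free substrate. If so, what the substrate loses the partner loses too, and the number to carry is the partner's half-life at a given substrate charge:

partner's half-life = ln(2) × partner charge / (fall rate × substrate charge)

| flask | substrate | coupling partner | remark | time |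
|---|---|---|---|---|
| north-east | 0.069 M | 0.10 M | run made earlier |  |
| north | 1.2 M | 0.10 M | run made earlier |  |
| larch | 0.050 M | 0.100 M |  | 1.5 h |
| cedar | 0.10 M | 0.100 M |  | 1.5 h |
| birch | 0.20 M | 0.100 M |  | 1.5 h |
| oak | 0.40 M | 0.100 M |  | 1.5 h |
| ash | 0.80 M | 0.100 M |  | 1.5 h |

| run | time / min | target / % | substrate / % |
|---|---|---|---|
| north-east | 15.0 | 5.4 | 25.4 |
| north-east | 30.0 | 6.4 | 21.8 |
| north-east | 50.0 | 7.0 | 16.5 |
| north-east | 60.0 | 5.0 | 15.9 |
| north-east | 80.0 | 5.5 | 13.0 |
| north-east | 90.0 | 5.1 | 11.2 |
| north | 8.00 | 2.7 | 31.6 |
| north | 12.0 | 2.4 | 32.6 |
| north | 20.0 | 0.5 | 31.2 |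
| north | 30.0 | 1.5 | 31.4 |
| north | 50.0 | 0.7 | 31.3 |
| north | 90.0 | 0.5 | 31.3 |

(each reading ± 0.5 percentage points)

- [target] at the end for larch, cedar, birch, oak, ash, in this order
- the course of these numbers from the first flask to the last (hardly changes / rises, then falls / falls all the way / rises all the way / falls, then rises)

- "hardly changes" means that all values lie within two and a half points (for a concentration: within two and a half percent of the largest)

For birch this gives 31.7 min, and for larch 127 min, each with the substrate charge taken as it stands at the start; the larch charge is half the partner charge, so the larch figure holds for the start of that flask. For the north run it gives 5.29 min, shorter than the first reading at 8.00 min, and the substrate stands flat from there on.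

Now I turn the settings. Raising the substrate charge from the low end raises the starting coupling rate in step with it. At the high end, with the substrate in excess of the partner and the time fixed, the partner's half-life shortens and the partner left falls exponentially with the charge. Time enters through the lag of the target behind the coupling, which I read roughly as 50.0 min from the highest north-east target reading, at a scatter of 0.5 percentage points. I take the target at the end to follow the coupling rate one lag earlier, and that rate, which goes as charge times partner left, turns at

turning charge = partner charge / (fall rate × (time − lag)) = 0.229 M

The forecast gives 0.003 M, 0.005 M, 0.006 M, 0.005 M, 0.003 M, a course that rises, then falls, on grounds other than mine: “More substrate therefore gives a higher peak but greater loss”.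

The flasks give 0.00249 M, 0.00412 M, 0.00501 M, 0.00371 M, 0.00270 M; the course rises, then falls, birch stands highest, and the row turns at 0.19 M, where I had 0.229 M.

    substrate + coupling partner → intermediate + by-product (k = 0.00820 M⁻¹ s⁻¹)
    intermediate ⇌ target (K = 0.750, k = 0.00180 s⁻¹)
    intermediate ⇌ isomer of the product (K = 18.0, k = 8.30 × 10⁻⁴ s⁻¹)
    substrate ⇌ dormant form (K = 1.90, k = 0.0120 s⁻¹)
    target → over-reaction product (k = 5.60 × 10⁻⁴ s⁻¹)

From its starting half-life I reckon the partner left at 0.750 h as 78.2% in larch, where 75.7% stands, and as 37.4% in birch, where 29.7% stands. In larch, substrate and dormant form relax into each other, both ways together, with a half-life of 0.631 min, far shorter than the 4.6 h of the partner by the coupling at 1.50 h, and at 0.750 h they stand at 17.3% and 34.1% of the substrate charged.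

The data are calculated from invented constants; scatter was added.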